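**Retrosynthetic overview**

1. The methyl ester and the free 8-OH are released together by methanolysis of an eight-membered unsaturated lactone that ties C15 to O8; C17 is carried as a 4-methoxybenzyl-protected carbinol and oxidised at the end.
2. Key disconnection C13=C14: ring-closing metathesis of a C8 acrylate with the isopropenyl terminus at C13. It rests on ring B (labdane numbering): the axial O8, syn to the C10 methyl, and the equatorial C11–C12 chain on C9 are gauche, so the ring O8–C15–C14=C13–C12–C11–C9–C8 closes readily and can hold only a cis alkene, which is the Z enoate.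
3. The C8 carbinol comes from the C8 ketone by sulfur ylide epoxidation (equatorial attack, axial O) and opening at C17. The isopropenyl group is coupled at C12 before that, while C8 is still a ketone, because a C12 halide beside a free 8-OH would close to the 8,12-ether.
4. Rings A and B with C3, C5, C9 and C10 come from andrographolide (double ozonolysis, C19 deoxygenation); the only ring formed is the temporary lactone (step 13), opened again in step 15.

Key step: step 13

Remark (assumption): α is the face of the C10 methyl (C20) in this antipodal series, β the face of H5 and H9. Nucleophiles are taken to attack the C8 ketone from the equatorial β direction, as is usual for cyclohexanones with a syn-axial 3-methyl group.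

**Route**

Step 1
Reactants: 1 andrographolide
Product: 2 andrographolide 3,19-acetonide (14-OH free)
Conditions: 2,2-dimethoxypropane, PPTS (cat.), CH2Cl2/acetone, 40 °C
Reagents that add atoms: 2,2-dimethoxypropane, COC(C)(C)OC
Why: Acid-catalysed transketalisation ties the 3-OH/19-OH 1,3-diol into a six-membered dioxane and leaves the lone 14-OH alone, which keeps ring A inert while the side chain is cut away.

Step 2
Reactants: 2 andrographolide 3,19-acetonide
Product: 4 keto aldehyde acetonide (C8 ketone; C9–CH2–CHO), via bis(methoxy hydroperoxide) 3 (not isolated)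
Conditions: O3, CH2Cl2/MeOH (4:1), −78 °C; then Me2S, −78 °C → rt
Reagents that add atoms: ozone, [O-][O+]=O
Why: Ozonolysis with reductive work-up: ozone cleaves the exocyclic C8=C17 and, in excess, the conjugated C12=C13 alkene, methanol traps the two carbonyl oxides as methoxy hydroperoxides and Me2S reduces them, so that C8 becomes a ketone and C12 an aldehyde while C17 and the lactone carbons C13–C16 are lost and C9 keeps its stable equatorial side chain.

Step 3
Reactants: 4 keto aldehyde acetonide
Product: 5 hydroxy ketone acetonide (C9–CH2CH2OH; C8 ketone)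
Conditions: NaBH4 (0.35 equiv), CH2Cl2/EtOH (7:3), −78 °C
Reagents that add atoms: none
Why: Chemoselective borohydride reduction, in which the unhindered aldehyde is reduced far faster at −78 °C than the α-branched ring ketone.

Step 4
Reactants: 5 hydroxy ketone acetonide
Product: 6 bromo ketone acetonide (C9–CH2CH2Br)
Conditions: CBr4, PPh3, CH2Cl2, 0 °C
Reagents that add atoms: carbon tetrabromide, BrC(Br)(Br)Br
Why: Appel bromination replaces the primary hydroxyl by SN2 displacement of the alkoxyphosphonium ion under neutral conditions that spare acetonide and ketone, and no C8 carbinol is present yet that could close the 8,12-ether.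

Step 5
Reactants: 6 bromo ketone acetonide; 7 2-bromopropene
Product: 8 isopropenyl ketone acetonide (C9–CH2CH2–C(CH3)=CH2; C8 ketone)
Conditions: NiBr2(dme) (10 mol%), 4,4'-di-tert-butyl-2,2'-bipyridine (10 mol%), Mn powder (2 equiv), NaI (0.25 equiv), 7 (3 equiv), DMPU, 25 °C
Reagents that add atoms: 2-bromopropene 7, CC(Br)=C
Why: Nickel-catalysed reductive cross-electrophile coupling joins the primary alkyl bromide (as a radical) to the alkenyl bromide (after its oxidative addition to zerovalent nickel) with Mn as terminal reductant, and since no organomagnesium reagent or strong base is present the C8 ketone is neither attacked nor enolised.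

Step 6
Reactants: 8 isopropenyl ketone acetonide
Product: 9 keto diol (3α-OH and 19-OH free)
Conditions: AcOH/H2O (7:3), 25 °C
Reagents that add atoms: none
Why: Acid-catalysed ketal hydrolysis frees the 3,19-diol under conditions too mild to hydrate or shift the 1,1-disubstituted alkene.

Step 7
Reactants: 9 keto diol
Product: 10 19-tosylate (3α-OH free)
Conditions: TsCl (1.3 equiv), pyridine, 0 °C → rt
Reagents that add atoms: 4-toluenesulfonyl chloride, Cc1ccc(cc1)S(=O)(=O)Cl
Why: Sulfonylation is selective for the primary, though neopentyl, 19-OH over the secondary 3-OH flanked by the quaternary C4.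

Step 8
Reactants: 10 19-tosylate
Product: 12 keto alcohol with gem-dimethyl C4 (3α-OH free), via neopentyl iodide 11 (not isolated)
Conditions: NaI, Zn dust, HMPA, 105 °C
Reagents that add atoms: none
Why: Iodide displaces the neopentyl tosylate in the dipolar aprotic solvent and zinc reduces the resulting iodide by electron transfer (a classical deoxygenation of C4 hydroxymethyl groups in terpenoids), which leaves ketone and alkene untouched and turns C4 into a gem-dimethyl carbon that is no longer stereogenic.

Step 9
Reactants: 12 keto alcohol
Product: 13 3-O-TBS ketone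
Conditions: TBSOTf (1.3 equiv), 2,6-lutidine, CH2Cl2, −78 → 0 °C
Reagents that add atoms: tert-butyldimethylsilyl trifluoromethanesulfonate, CC(C)(C)[Si](C)(C)OS(=O)(=O)C(F)(F)F
Why: Silylation with the silyl triflate and a hindered pyridine base protects the hindered equatorial 3-OH at low temperature without enolising the ketone.

Step 10
Reactants: 13 3-O-TBS ketone; 14 trimethylsulfonium iodide
Product: 15 8α,17-epoxide (spiro epoxide at C8; O axial and syn to C20; C17 equatorial)
Conditions: 14, n-BuLi, THF, −10 °C; then 13, −10 °C → rt
Reagents that add atoms: trimethylsulfonium iodide 14, C[S+](C)C.[I-]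
Why: Corey–Chaykovsky epoxidation, in which the sulfur ylide adds irreversibly to the C8 carbonyl from the equatorial β direction because the axial approach is blocked by the syn-axial C10 methyl, so that ring closure of the betaine places O8 axial (α) and C17 equatorial, the C8 configuration of the target.

Step 11
Reactants: 15 8α,17-epoxide
Product: 16 tertiary alcohol (8α-OH axial; C17–O–CH2C6H4-4-OMe; 3-O-TBS)
Conditions: 4-methoxybenzyl alcohol (5 equiv), NaH (3 equiv), DMF, 70 °C; then H2O
Reagents that add atoms: 4-methoxybenzyl alcohol, COc1ccc(CO)cc1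
Why: Base-mediated epoxide opening by SN2 attack of the alkoxide at the unsubstituted carbon C17 leaves the C8 configuration untouched and delivers the axial tertiary alcohol with O17 already protected as an ether that cannot migrate to O8.

Step 12
Reactants: 16 tertiary alcohol; 17 acryloyl chloride
Product: 19 8-O-acrylate (metathesis precursor), via potassium alkoxide 18 (not isolated)
Conditions: KN(SiMe3)2 (1.05 equiv), THF, −78 °C; then 17, −78 → −20 °C
Reagents that add atoms: acryloyl chloride 17, C=CC(=O)Cl
Why: O-Acylation of a preformed potassium alkoxide with an acid chloride at low temperature is the standard esterification of a hindered tertiary alcohol, O3 is silylated so only O8 reacts, and the benzyl-type ether on O17 (unlike a silyl ether or an ester) cannot shift to the neighbouring alkoxide.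

Step 13
Reactants: 19 8-O-acrylate
Product: 20 eight-membered (Z)-enoate lactone (C15 acyl on O8; C13=C14 in the ring; O17-PMB; 3-O-TBS)
Conditions: second-generation Hoveyda–Grubbs catalyst RuCl2(SIMes)(=CH-C6H4-2-OiPr) (10 mol% in two portions), 1,4-benzoquinone (20 mol%), toluene (0.002 M), 100 °C, Ar sparge
Reagents that add atoms: none
Why: The ruthenium alkylidene is expected to exchange onto one terminal alkene, add across the other within a ruthenacyclobutane and cyclorevert, so that C13=C14 is formed and ethylene is lost. The closest known reaction type is ring-closing metathesis of acrylate esters with 1,1-disubstituted alkenes to β-methyl α,β-unsaturated lactones using second-generation ruthenium catalysts, applied here to an eight-membered ring on a tertiary ester. The single ring that closes, O8–C15–C14=C13–C12–C11–C9–C8, is formed by metathesis with both alkene carbons inside the ring (endocyclic C13=C14) and is cis-fused to ring B. No stereocentre is created, and C8 and C9 are not touched. The step needs Z geometry and cyclisation instead of oligomerisation: the first is secured by the ring size, since an eight-membered ring cannot hold a trans trisubstituted alkene, so C12 and C15 end up cis; the second by high dilution, removal of ethylene and the rigid trans-decalin, which holds the axial O8 and the equatorial C11 chain gauche and keeps the two alkenes within reach. Benzoquinone suppresses ruthenium hydride migration of the isopropenyl double bond, and the 4-methoxybenzyl and silyl ethers are spectators.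

Step 14
Reactants: 20 eight-membered (Z)-enoate lactone
Product: 21 17-hydroxy eight-membered lactone
Conditions: DDQ (1.5 equiv), CH2Cl2/pH 7 buffer (10:1), 0 °C → rt
Reagents that add atoms: none
Why: Oxidative cleavage of the 4-methoxybenzyl ether by DDQ (hydride abstraction and hydrolysis of the oxocarbenium ion) frees 17-OH while O8 is still acylated, so no cyclic anisylidene acetal can form, and the silyl ether and the enoate are inert.

Step 15
Reactants: 21 17-hydroxy eight-membered lactone
Product: 23 diol methyl ester (methyl (13Z)-enoate; 8α-OH and 17-OH free; 3-O-TBS), via nine-membered lactone 22 (not isolated)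
Conditions: K2CO3 (0.5 equiv), MeOH, 0 °C → rt
Reagents that add atoms: methanol, CO
Why: Base-catalysed transesterification, in which the 17-alkoxide is expected to take over the acyl group from the tertiary O8 through a five-membered tetrahedral intermediate (1,2-acyl shift) and methoxide then opens the resulting primary medium-ring lactone to the methyl ester, leaving the Z geometry untouched and releasing 8-OH and 17-OH together.

Step 16
Reactants: 23 diol methyl ester
Product: 24 17-aldehyde (8α-hydroxy-17-oxo; 3-O-TBS)
Conditions: (COCl)2, DMSO, CH2Cl2, −78 °C; then Et3N, −78 → 0 °C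
Reagents that add atoms: none
Why: Swern oxidation turns the primary 17-OH into the aldehyde, the tertiary 8-OH cannot be oxidised, the quaternary C8 cannot epimerise, and activated DMSO does not cleave the 1,2-diol as periodate-type oxidants would.

Step 17
Reactants: 24 17-aldehyde
Product: 25 target, methyl (13Z)-3α,8α-dihydroxy-17-oxolabd-13-en-15-oate of the antipodal series
Conditions: HF·pyridine, THF, 0 °C → rt
Reagents that add atoms: none
Why: Fluoride-mediated desilylation with HF·pyridine removes the 3-O-silyl group under mildly acidic conditions that avoid base-induced α-ketol rearrangement of the hydroxy aldehyde and conjugate addition of 8-OH to the enoate.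

**Compound list**

1 | andrographolide | C[C@@]12CC[C@H]([C@@]([C@H]1CCC(=C)[C@H]2C/C=C/3\[C@@H](COC3=O)O)(C)CO)O | starting material
2 | andrographolide 3,19-acetonide | C[C@@]12CC[C@H]([C@@]([C@H]1CCC(=C)[C@H]2C/C=C/3\[C@@H](COC3=O)O)(C)COC4(C)C)O4 | intermediate
3 | bis(methoxy hydroperoxide) at C8 and C12 of the acetonide core (mixture at the two new centres) | C[C@@]12CC[C@H]([C@@]([C@H]1CCC(OC)(OO)[C@H]2CC(OC)OO)(C)COC3(C)C)O3 | intermediate
4 | keto aldehyde acetonide (C8 ketone, C12 aldehyde) | C[C@@]12CC[C@H]([C@@]([C@H]1CCC(=O)[C@H]2CC=O)(C)COC3(C)C)O3 | intermediate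
5 | hydroxy ketone acetonide (12-OH) | C[C@@]12CC[C@H]([C@@]([C@H]1CCC(=O)[C@H]2CCO)(C)COC3(C)C)O3 | intermediate
6 | bromo ketone acetonide (12-Br) | C[C@@]12CC[C@H]([C@@]([C@H]1CCC(=O)[C@H]2CCBr)(C)COC3(C)C)O3 | intermediate
7 | 2-bromopropene | CC(Br)=C | starting material
8 | isopropenyl ketone acetonide (C9 chain 3-methylbut-3-enyl) | C[C@@]12CC[C@H]([C@@]([C@H]1CCC(=O)[C@H]2CCC(C)=C)(C)COC3(C)C)O3 | intermediate
9 | keto diol (3α-OH, 19-OH) | C[C@@]12CC[C@H]([C@@]([C@H]1CCC(=O)[C@H]2CCC(C)=C)(C)CO)O | intermediate
10 | 19-tosylate of the keto diol | C[C@@]12CC[C@H]([C@@]([C@H]1CCC(=O)[C@H]2CCC(C)=C)(C)COS(=O)(=O)c3ccc(C)cc3)O | intermediate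
11 | 19-iodide (neopentyl iodide) | C[C@@]12CC[C@H]([C@@]([C@H]1CCC(=O)[C@H]2CCC(C)=C)(C)CI)O | intermediate
12 | keto alcohol with gem-dimethyl C4 (3α-OH) | C[C@@]12CC[C@H](C([C@H]1CCC(=O)[C@H]2CCC(C)=C)(C)C)O | intermediate
13 | 3-O-TBS ketone | C[C@@]12CC[C@H](C([C@H]1CCC(=O)[C@H]2CCC(C)=C)(C)C)O[Si](C)(C)C(C)(C)C | intermediate
14 | trimethylsulfonium iodide | C[S+](C)C.[I-] | starting material
15 | 8α,17-epoxide (O axial, C17 equatorial) | C=C(C)CC[C@H]1[C@]2(C)CC[C@@H](O[Si](C)(C)C(C)(C)C)C(C)(C)[C@H]2CC[C@]13CO3 | intermediate
16 | tertiary alcohol (8α-OH, 17-O-PMB, 3-O-TBS) | C=C(C)CC[C@H]1[C@]2(C)CC[C@@H](O[Si](C)(C)C(C)(C)C)C(C)(C)[C@H]2CC[C@]1(O)COCc3ccc(OC)cc3 | intermediate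
17 | acryloyl chloride | C=CC(=O)Cl | starting material
18 | potassium 8-alkoxide of 16 | C=C(C)CC[C@H]1[C@]2(C)CC[C@@H](O[Si](C)(C)C(C)(C)C)C(C)(C)[C@H]2CC[C@]1([O-])COCc3ccc(OC)cc3.[K+] | intermediate
19 | 8-O-acrylate with isopropenyl side chain (metathesis precursor) | C=C(C)CC[C@H]1[C@]2(C)CC[C@@H](O[Si](C)(C)C(C)(C)C)C(C)(C)[C@H]2CC[C@]1(OC(=O)C=C)COCc3ccc(OC)cc3 | intermediate
20 | eight-membered (Z)-enoate lactone (O8–C15, 17-O-PMB, 3-O-TBS) | O=C3/C=C(/C)CC[C@H]1[C@]2(C)CC[C@@H](O[Si](C)(C)C(C)(C)C)C(C)(C)[C@H]2CC[C@]1(O3)COCc4ccc(OC)cc4 | intermediate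
21 | 17-hydroxy eight-membered lactone | O=C3/C=C(/C)CC[C@H]1[C@]2(C)CC[C@@H](O[Si](C)(C)C(C)(C)C)C(C)(C)[C@H]2CC[C@]1(O3)CO | intermediate
22 | nine-membered lactone (O17–C15, 8α-OH free) | O=C3/C=C(/C)CC[C@H]1[C@]2(C)CC[C@@H](O[Si](C)(C)C(C)(C)C)C(C)(C)[C@H]2CC[C@]1(O)CO3 | intermediate
23 | diol methyl ester (13Z; 8α-OH, 17-OH; 3-O-TBS) | COC(=O)/C=C(/C)CC[C@H]1[C@]2(C)CC[C@@H](O[Si](C)(C)C(C)(C)C)C(C)(C)[C@H]2CC[C@]1(O)CO | intermediate
24 | 17-aldehyde (3-O-TBS) | COC(=O)/C=C(/C)CC[C@H]1[C@]2(C)CC[C@@H](O[Si](C)(C)C(C)(C)C)C(C)(C)[C@H]2CC[C@]1(O)C=O | intermediate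
25 | CNP0135080.1, methyl (13Z)-3α,8α-dihydroxy-17-oxolabd-13-en-15-oate (antipodal series) | COC(=O)/C=C(/C)CC[C@H]1[C@]2(C)CC[C@@H](O)C(C)(C)[C@H]2CC[C@]1(O)C=O | target

**Step count**

Total step count: 17. Longest linear sequence: 17 steps (1 → 25); 7, 14 and 17 are bought.

**Steps most likely to fail**

Step 13 (ring-closing metathesis). The ruthenium carbene may fail to engage the 1,1-disubstituted alkene across an eight-membered ring, so that acrylate dimerisation, migration of the isopropenyl double bond or catalyst decay wins over ring closure. The fallback keeps the O8 tether but closes it by intramolecular Horner–Wadsworth–Emmons olefination; it sets out from alcohol 16 and returns at lactone 20. Alcohol 16 is esterified with diethylphosphonoacetic acid and DCC (acylation through the phosphonoketene, which tolerates hindered tertiary alcohols) to give phosphonoacetate F1. Lemieux–Johnson cleavage of the isopropenyl group (OsO4 cat., NaIO4, 2,6-lutidine, dioxane/H2O) gives keto phosphonate F2. LiCl and DBU in MeCN at high dilution (Masamune–Roush conditions) should then close lactone 20, whose geometry is again fixed as Z by the ring.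

Step 15 (lactone methanolysis). If acyl substitution is slow, the liberated tertiary 8-alkoxide may add to C13 of the enoate (six-membered ether by conjugate addition), or prolonged exposure to methoxide may erode the Z geometry. The fallback replaces transesterification by hydrolysis and O-methylation; it sets out from hydroxy lactone 21 and returns at diol ester 23. LiOH in THF/H2O opens the lactone to hydroxy acid F3, whose carboxylate is not a conjugate acceptor, and neutral esterification with trimethylsilyldiazomethane in toluene/MeOH gives 23.

Step 5 (reductive coupling). Reduction or homocoupling of the alkyl bromide may outrun cross-coupling in the nickel cycle. The fallback uses a preformed organozinc and palladium catalysis; it sets out from bromide 6 and returns at ketone 8. Zinc insertion (Zn dust, LiCl, THF, 50 °C) gives alkylzinc bromide F4, which does not add to the ketone, and Negishi coupling with 2-bromopropene 7 (Pd(PPh3)4, THF, 40 °C) gives 8.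

**Further compounds**

F1 | step 13 | 8-O-(diethylphosphonoacetyl) ester of 16 | C=C(C)CC[C@H]1[C@]2(C)CC[C@@H](O[Si](C)(C)C(C)(C)C)C(C)(C)[C@H]2CC[C@]1(OC(=O)CP(=O)(OCC)OCC)COCc3ccc(OC)cc3
F2 | step 13 | keto phosphonate (C13 methyl ketone, 8-O-phosphonoacetate) | CC(=O)CC[C@H]1[C@]2(C)CC[C@@H](O[Si](C)(C)C(C)(C)C)C(C)(C)[C@H]2CC[C@]1(OC(=O)CP(=O)(OCC)OCC)COCc3ccc(OC)cc3
F3 | step 15 | (13Z)-hydroxy acid (8α-OH, 17-OH, 3-O-TBS) | OC(=O)/C=C(/C)CC[C@H]1[C@]2(C)CC[C@@H](O[Si](C)(C)C(C)(C)C)C(C)(C)[C@H]2CC[C@]1(O)CO
F4 | step 5 | alkylzinc bromide from 6 | C[C@@]12CC[C@H]([C@@]([C@H]1CCC(=O)[C@H]2CC[Zn]Br)(C)COC3(C)C)O3
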